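**Plan**
- Numbering: ring B is the central ring, with OH at position 1, allyl at position 2, ring A at position 4 and ring C at position 6; in each outer ring carbon 1 is the biaryl carbon, carbon 2 bears OH and carbon 5 bears allyl; each arm chain is counted from chain carbon 1 (CH2O) to chain carbon 5 (aryl-bearing).
- Enabling feature: in ring A and in ring C the oxygen-bearing carbon 2 lies between the biaryl carbon 1 and an unsubstituted CH (carbon 3) and para to the allyl-bearing carbon 5, so it can be one molecule of carbon monoxide joining the two ends of a 3-allyl-5-arylpenta-2,4-dienyl chain.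
- Retrosynthesis: first the two bonds flanking carbon 2 in ring A and in ring C are cut (twofold carbonylative [5+1] benzannulation), then the bond between chain carbons 3 and 4 of each arm (Suzuki coupling), then the alkene between chain carbons 4 and 5 of each arm back to formyl groups at positions 4 and 6 of ring B (boron–Wittig olefination), then the allyl bond at position 2 of ring B (Claisen rearrangement).
- Forward: ring B is bought as 4-hydroxyisophthalaldehyde and allylated at position 2, both five-carbon arms are attached, rings A and C are closed together in one carbonylation, and deprotection ends the route.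
- Stereochemistry: the target has no stereocentre; only the arm geometry matters, (4E) from the boron–Wittig step and (2Z) from trans-hydroalumination/iodination carried through a stereoretentive coupling, which pre-sets the cisoid triene.

Key step: step 9

Remark: the phenol of ring B is carried as a methoxymethyl (MOM) ether so that the final deprotection needs no Lewis acid beside three allyl groups; LiTMP is taken as a commercial solution.

**Step 1**
Reactants: 1 4-hydroxyisophthalaldehyde; 2 allyl bromide
Product: 3 4-(allyloxy)isophthalaldehyde
Conditions: K2CO3, DMF, 50 °C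
Reagents that add atoms: none
Why: Williamson etherification of the acidic, doubly formyl-activated phenol should be clean and leaves the aldehydes untouched.

**Step 2**
Reactants: 3 4-(allyloxy)isophthalaldehyde
Product: 4 5-allyl-4-hydroxyisophthalaldehyde
Conditions: 1,2-dichlorobenzene, 180 °C, argon
Reagents that add atoms: none
Why: The aromatic Claisen rearrangement ([3,3]-sigmatropic shift, then tautomerisation) can deliver the allyl group only to the single free ortho position, because the other ortho carbon and the para carbon carry formyl groups.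

**Step 3**
Reactants: 4 5-allyl-4-hydroxyisophthalaldehyde
Product: 5 5-allyl-4-(methoxymethoxy)isophthalaldehyde
Conditions: MOMCl, i-Pr2NEt, CH2Cl2, 0 °C to rt
Reagents that add atoms: chloromethyl methyl ether (MOMCl), COCCl
Why: Base-mediated O-alkylation gives an acetal ether that should tolerate the lithium amide, the palladium steps and hot Ac2O/NEt3, and is removed by dilute acid at the end.

**Step 4**
Reactants: 5 5-allyl-4-(methoxymethoxy)isophthalaldehyde
Product: 6 2,2'-{[5-allyl-4-(methoxymethoxy)-1,3-phenylene]di[(E)-ethene-2,1-diyl]}bis(4,4,5,5-tetramethyl-1,3,2-dioxaborolane)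
Conditions: CH2(Bpin)2, LiTMP, THF, 0 °C; then 5, −78 °C to rt
Reagents that add atoms: bis[(pinacolato)boryl]methane, CC1(C)OB(CB2OC(C)(C)C(C)(C)O2)OC1(C)C
Why: In this boron–Wittig olefination the lithiated diborylmethane adds to each non-enolisable aldehyde and syn B–O elimination should give the (E)-alkenylboronate at both sites.

**Step 5**
Reactants: 7 propargyl alcohol; 2 allyl bromide
Product: 8 hex-5-en-2-yn-1-ol
Conditions: CuI (cat.), K2CO3, n-Bu4NI (cat.), DMF, rt
Reagents that add atoms: none
Why: CuI-mediated allylation of the terminal alkyne under carbonate gives the skipped enyne without a base strong enough to isomerise it.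

**Step 6**
Reactants: 8 hex-5-en-2-yn-1-ol
Product: 10 (Z)-3-iodohexa-2,5-dien-1-ol, via vinylalanate 9 (not isolated)
Conditions: NaAlH2(OCH2CH2OMe)2, THF, 0 °C to rt; then I2, THF, −78 to 0 °C
Reagents that add atoms: iodine, II
Why: Alkoxide-directed trans-hydroalumination of the propargylic alcohol places aluminium on carbon 3 in a five-membered alanate, and iodinolysis with retention fixes iodine cis to CH2OH while the isolated terminal alkene is inert to the hydride.

**Step 7**
Reactants: 6 bis(alkenylboronate); 10 (Z)-3-iodohexa-2,5-dien-1-ol
Product: 11 (2Z,2'Z,4E,4'E)-5,5'-[5-allyl-4-(methoxymethoxy)-1,3-phenylene]bis(3-allylpenta-2,4-dien-1-ol)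
Conditions: PdCl2(dppf) (cat.), aq. K3PO4, THF, 45 °C, degassed
Reagents that add atoms: none
Why: Twofold Suzuki–Miyaura alkenyl–alkenyl coupling proceeds with retention at both partners, so the (E)-styryl and (Z)-iodoalkene geometries should be carried into the (2Z,4E)-dienols, and the free allylic alcohols tolerate the mild phosphate base.

**Step 8**
Reactants: 11 bis(dienol)
Product: 12 diacetate of 11, the bis[(2Z,4E)-3-allyl-5-arylpenta-2,4-dienyl acetate]
Conditions: Ac2O, pyridine, DMAP (cat.), CH2Cl2, 0 °C to rt
Reagents that add atoms: acetic anhydride, CC(=O)OC(C)=O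
Why: DMAP-catalysed acetylation of the primary allylic alcohols is standard, and the basic medium avoids ionising the pentadienyl system.

**Step 9**
Reactants: 12 bis(pentadienyl acetate); 13 carbon monoxide
Product: 16 5,5',5''-triallyl-4'-(methoxymethoxy)-[1,1':3',1''-terphenyl]-2,2''-diyl diacetate, via bis(dienylketene) 14 (not isolated), via bis(cyclohexadienone) 15 (not isolated)
Conditions: PdCl2(PPh3)2 (cat.), CO (60 atm), Ac2O, NEt3, toluene, 140 °C, autoclave
Reagents that add atoms: acetic anhydride, CC(=O)OC(C)=O
Why: PdCl2(PPh3)2 is reduced under CO/NEt3 to zerovalent palladium, which ionises each primary allylic acetate of 12 to a π-allyl-type pentadienyl complex of divalent palladium; CO inserts at the CH2 terminus (forming the bond between carbons 2 and 3 of ring A and of ring C) and NEt3 converts each acyl complex into a dienylketene arm of 14. Each ketene closes ring A or ring C by thermal disrotatory 6π electrocyclisation of the ketene carbon onto the aryl-bearing chain terminus (forming the bond between carbons 1 and 2 of each outer ring) to give the bis(cyclohexa-2,4-dienone) 15, whose ring CH next to the carbonyl is deprotonated by NEt3 and whose phenoxide is O-acetylated by Ac2O to 16. The closest known reaction is the palladium-catalysed cyclocarbonylation of 2,4-pentadienyl acetates to phenyl acetates, in which a 5-aryl substituent ends up as a 2-acetoxybiaryl. The two sp3 carbons of 15 form without control and are erased on aromatisation, so no stereocentre remains. The step needs CO uptake at a chain terminus, a cisoid 2,3-alkene in each arm and survival of three skipped alkenes: the unhindered CH2 terminus is favoured, and insertion at the benzylic terminus would still place the carbonyl carbon between chain carbons 1 and 5; the (2Z) geometry of 12 holds the styryl unit cis to the acyl carbon and the allyl group on chain carbon 3 away from it. Excess NEt3 and Ac2O under high CO pressure should suppress Pd–H formation and β-hydride elimination, which would otherwise move the alkenes into conjugation.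

**Step 10**
Reactants: 16 terphenyl diacetate MOM ether
Product: 18 macranthol, via MOM diphenol 17 (not isolated)
Conditions: K2CO3, MeOH, rt; then 3 M aq. HCl, 50 °C
Reagents that add atoms: none
Why: Carbonate-mediated transesterification frees the two aryl acetates at room temperature, and acid-catalysed acetal exchange then removes the MOM group under conditions too mild to add to or cyclise onto the allyl groups.

**Compound list**
1 | 4-hydroxyisophthalaldehyde | O=Cc1ccc(O)c(C=O)c1 | starting material
2 | allyl bromide | C=CCBr | starting material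
3 | 4-(allyloxy)isophthalaldehyde | O=Cc1ccc(OCC=C)c(C=O)c1 | intermediate
4 | 5-allyl-4-hydroxyisophthalaldehyde | O=Cc1cc(CC=C)c(O)c(C=O)c1 | intermediate
5 | 5-allyl-4-(methoxymethoxy)isophthalaldehyde | COCOc1c(CC=C)cc(C=O)cc1C=O | intermediate
6 | 2,2'-{[5-allyl-4-(methoxymethoxy)-1,3-phenylene]di[(E)-ethene-2,1-diyl]}bis(4,4,5,5-tetramethyl-1,3,2-dioxaborolane) | COCOc1c(CC=C)cc(/C=C/B2OC(C)(C)C(C)(C)O2)cc1/C=C/B3OC(C)(C)C(C)(C)O3 | intermediate
7 | propargyl alcohol | C#CCO | starting material
8 | hex-5-en-2-yn-1-ol | C=CCC#CCO | intermediate
9 | sodium cyclic vinylalanate, ring O–Al–C(allyl)=CH–CH2 with two 2-methoxyethoxy groups on aluminium (not isolated) | [Na+].C=CCC1=CCO[Al-]1(OCCOC)OCCOC | intermediate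
10 | (Z)-3-iodohexa-2,5-dien-1-ol (iodine cis to CH2OH) | C=CC/C(I)=C/CO | intermediate
11 | (2Z,2'Z,4E,4'E)-5,5'-[5-allyl-4-(methoxymethoxy)-1,3-phenylene]bis(3-allylpenta-2,4-dien-1-ol) | COCOc1c(CC=C)cc(/C=C/C(CC=C)=C\CO)cc1/C=C/C(CC=C)=C\CO | intermediate
12 | diacetate of 11, bis[(2Z,4E)-3-allyl-5-arylpenta-2,4-dienyl acetate] | COCOc1c(CC=C)cc(/C=C/C(CC=C)=C\COC(C)=O)cc1/C=C/C(CC=C)=C\COC(C)=O | intermediate
13 | carbon monoxide | [C-]#[O+] | starting material
14 | bis(dienylketene), each arm (3Z,5E)-4-allyl-6-arylhexa-1,3,5-trien-1-one (not isolated) | COCOc1c(CC=C)cc(/C=C/C(CC=C)=C\C=C=O)cc1/C=C/C(CC=C)=C\C=C=O | intermediate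
15 | 6,6'-[5-allyl-4-(methoxymethoxy)-1,3-phenylene]bis(4-allylcyclohexa-2,4-dien-1-one), mixture of stereoisomers at the two sp3 ring carbons (not isolated) | COCOc1c(CC=C)cc(C2C=C(CC=C)C=CC2=O)cc1C3C=C(CC=C)C=CC3=O | intermediate
16 | 5,5',5''-triallyl-4'-(methoxymethoxy)-[1,1':3',1''-terphenyl]-2,2''-diyl diacetate | C=CCc1ccc(OC(C)=O)c(-c2cc(CC=C)c(OCOC)c(-c3cc(CC=C)ccc3OC(C)=O)c2)c1 | intermediate
17 | 5,5',5''-triallyl-4'-(methoxymethoxy)-[1,1':3',1''-terphenyl]-2,2''-diol (not isolated) | C=CCc1ccc(O)c(-c2cc(CC=C)c(OCOC)c(-c3cc(CC=C)ccc3O)c2)c1 | intermediate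
18 | macranthol, 5,5',5''-triallyl-[1,1':3',1''-terphenyl]-2,2'',4'-triol | C=CCc1ccc(O)c(-c2cc(CC=C)c(O)c(-c3cc(CC=C)ccc3O)c2)c1 | target

**Count**
Total steps: 10. Longest linear sequence: 8 steps (steps 1–4 and 7–10); steps 5–6 make the second coupling partner.

**Steps most likely to fail**

Step 9. What may go wrong: Pd–H-mediated migration of the skipped alkenes into conjugation at 140 °C, β-hydride elimination from the pentadienyl complex before CO insertion, and stalling after only one arm has closed. The fallback separates carbonylation from ring closure and sets out from diol 11. Methyl chloroformate and pyridine should give the bis(methyl carbonate) F1. Decarboxylative carbonylation of the allylic carbonates under neutral conditions (Pd(OAc)2, PPh3, CO 10 atm, 50 °C) should give the bis(methyl 3,5-dienoate) F2. Hydrolysis with LiOH in aqueous THF at 0 °C should give the bis(3,5-dienoic acid) F3. Heating F3 in Ac2O with NaOAc at 120 °C should form the mixed anhydride, eliminate to the same dienylketene and, after metal-free 6π electrocyclisation and acetylation, rejoin the route at 16.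

Step 7. What may go wrong: protodeboronation or oxidative homocoupling of the bis(alkenylboronate), an incomplete second coupling, and erosion of the Z geometry by palladium-mediated isomerisation. The fallback reverses the polarity of the coupling and sets out from dialdehyde 5 and iodide 10. Takai iodo-olefination of 5 (CHI3, CrCl2, THF, 0 °C) should give the bis[(E)-2-iodovinyl]arene F4. Miyaura borylation of 10 (B2pin2, PdCl2(PPh3)2, PPh3, KOPh, toluene, 50 °C) should give (E)-3-(pinacolboryl)hexa-2,5-dien-1-ol F5, with boron cis to CH2OH. Suzuki coupling of F4 with two equivalents of F5 (Pd(PPh3)4, aq. K3PO4, THF) rejoins the route at 11.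

Step 6. What may go wrong: delivery of aluminium to carbon 2 instead of carbon 3, hydride-induced isomerisation of the skipped enyne to an allene or conjugated enyne, and protonation of the alanate before iodine reaches it. The fallback works at the ester oxidation level and sets out from allyl bromide 2. CuI-mediated coupling of 2 with ethyl propiolate (CuI, K2CO3, n-Bu4NI, DMF) should give ethyl hex-5-en-2-ynoate F6. Anti-hydroiodination with NaI in acetic acid at 70 °C should give ethyl (Z)-3-iodohexa-2,5-dienoate F7. Reduction with i-Bu2AlH in CH2Cl2 at −78 °C rejoins the route at 10.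

**Further compounds**
F1 | step 9 | bis(methyl carbonate) of 11 | COCOc1c(CC=C)cc(/C=C/C(CC=C)=C\COC(=O)OC)cc1/C=C/C(CC=C)=C\COC(=O)OC
F2 | step 9 | dimethyl (3Z,3'Z,5E,5'E)-6,6'-[5-allyl-4-(methoxymethoxy)-1,3-phenylene]bis(4-allylhexa-3,5-dienoate) | COCOc1c(CC=C)cc(/C=C/C(CC=C)=C\CC(=O)OC)cc1/C=C/C(CC=C)=C\CC(=O)OC
F3 | step 9 | (3Z,3'Z,5E,5'E)-6,6'-[5-allyl-4-(methoxymethoxy)-1,3-phenylene]bis(4-allylhexa-3,5-dienoic acid) | COCOc1c(CC=C)cc(/C=C/C(CC=C)=C\CC(=O)O)cc1/C=C/C(CC=C)=C\CC(=O)O
F4 | step 7 | 1-allyl-3,5-bis[(E)-2-iodovinyl]-2-(methoxymethoxy)benzene | COCOc1c(CC=C)cc(/C=C/I)cc1/C=C/I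
F5 | step 7 | (E)-3-(4,4,5,5-tetramethyl-1,3,2-dioxaborolan-2-yl)hexa-2,5-dien-1-ol (boron cis to CH2OH) | C=CC/C(B1OC(C)(C)C(C)(C)O1)=C/CO
F6 | step 6 | ethyl hex-5-en-2-ynoate | C=CCC#CC(=O)OCC
F7 | step 6 | ethyl (Z)-3-iodohexa-2,5-dienoate | C=CC/C(I)=C/C(=O)OCC
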